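Substrate cannot touch free catalyst: free catalyst reacts with reagent, each turn begins there, and so the concentration that sets the order of the rate is free reagent.

substrate 0.20 mM; reagent 0.600 mM (fed, over 0.40 s); free catalyst 2.0 µM; time 5.0 s

- part of the substrate that has reacted at 5.0 s
- share of free reagent in free reagent and idle adduct together, at 5.0 s

- for released group the idle adduct is counted in
- run time (flask): 5.0 s

    reagent + free catalyst → catalyst intermediate A (k1 = 1.1 × 10⁵ /M/s)
    substrate + catalyst intermediate A ⇌ catalyst intermediate B (K2 = 30000 /M, k2 = 1.1 × 10⁷ /M/s)
    catalyst intermediate B ⇌ released group + catalyst intermediate C (K3 = 5.3 × 10⁻⁴ M, k3 = 330 /s)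
    catalyst intermediate C → free catalyst + product (k4 = 160 /s)
    reagent + released group ⇌ idle adduct, settled at all times (K5 = 4400 /M)
    reagent ⇌ dormant form (K6 = 0.72, k6 = 0.32 /s)

Which given numbers must be known well? An error in the catalyst charge passes unchanged into the capture rate, and an error in k1 passes somewhat damped. K6 counts less, entering through one fraction: reagent and dormant form relax with a half-life of 0.907 s, short against 5.0 s, which leaves free reagent this fraction of the pool:

s = 0.581

k3 and k4 count little, because one capture at that fraction of the charge takes 26.1 ms, longer than the 9.28 ms of both later steps, so while substrate lasts free catalyst is the resting state, with this fraction of the catalyst: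

f = 0.737

Substrate binding, at 2200 /s at the start, outruns capture and drops out while substrate lasts, and the feed is short against the time. K5 stays out of this reckoning for c, which therefore overstates the pool by what idle adduct holds. With s and f, the capture constant, the pseudo-first-order rate at which catalyst draws down the reagent pool, is

k = 0.0943 /s

By 5.0 s the pool can lose this fraction of its charge:

b = 0.376

Substrate, the limiting reagent, needs a third, which is less, so c comes to 100 %, with a thin margin. For fr, setting released group equal to the substrate charge gives the bound 53.2 %.

The forecast gave 99.5 % (93 % to 100 %) and 67 % (62 % to 72 %), holding the cycle “limited mainly by reagent capture of free catalyst”. The flask gives c = 99.6 % and fr = 66.6 %.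

The flask charged with 0.15 mM of reagent holds 0.750 equivalents, so there reagent is the shorter charge. Capture takes 104 ms, f rises to 0.918, and the capture constant rises from 0.0943 /s to 0.117 /s. The pool then loses 0.444 of its charge, which reckons to c = 33.3 %. That flask gives 33.3 %, with free catalyst at 95.3 % of the catalyst charged and reagent at 25.8 % of its own charge.

The rate constants were chosen freely.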